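**Retrosynthetic overview**
1. Target 6 (2',8''-biluteolin) is cut only at the interflavone biaryl bond: ring B carbon C6' of luteolin unit 1 (ortho to C1', para to 3'-OH; called 2' in the biflavone name) to ring A carbon C8 of unit 2.
2. Both carbons are nucleophilic in luteolin. Ring B of unit 1 is therefore oxidised to the ortho-quinone 4, an aryl-cation (vinylogous enolonium) equivalent, and C8 of a second luteolin adds to it in Michael fashion, followed by rearomatisation.
3. The nucleophilic luteolin carries its catechol as the diphenylmethylene ketal 3, so it cannot be oxidised; the ketal is removed last by hydrogenolysis.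
4. No ring of the target is built: all six rings come from two molecules of luteolin 1. Order: temporary dioxole ring on (step 1), biaryl bond (step 2), dioxole off (step 3).

Assumption: the SMILES has no stereodescriptor and the molecule has no stereocentre; the biaryl axis is taken as not configurationally defined, so no stereocontrol is needed.

**Route**

Step 1
Reactants: 1 luteolin (5,7,3',4'-tetrahydroxyflavone); 2 dichlorodiphenylmethane
Product: 3 luteolin 3',4'-O-diphenylmethylene ketal [2-(2,2-diphenyl-1,3-benzodioxol-5-yl)-5,7-dihydroxy-4H-chromen-4-one]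
Conditions: Ph2CCl2 (1.5 equiv), Ph2O, 175 °C, 30 min, N2 sweep; precipitate with petroleum ether
Reagents that add atoms: dichlorodiphenylmethane, ClC(Cl)(c1ccccc1)c1ccccc1
Why: Catechol-selective ketalisation (double substitution of the gem-dichloride via a diaryl oxocarbenium ion), the reaction type established for quercetin; only the vicinal 3',4'-diol can close a five-membered benzodioxole, the 5-OH is tied up in a hydrogen bond to C4=O and a 7-O-monoether would revert under the HCl released; no stereocentre is formed.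

Step 2
Reactants: 1 luteolin (1.0 equiv, limiting); 3 luteolin 3',4'-O-diphenylmethylene ketal (3.0 equiv, excess recovered)
Product: 5 2',8''-biluteolin 3''',4'''-O-diphenylmethylene ketal, via luteolin ortho-quinone 4 (not isolated)
Conditions: 1, NaIO4 (0.95 equiv), acetone/aq. NaOAc–AcOH buffer pH 5 (2:1), 0 °C, 2 min; then cannulate over 30 min into 3 (3 equiv), acetone/aq. NaHCO3 pH 8.5 (2:1), 0 °C to rt, argon
Reagents that add atoms: none
Why: Proposed new method: two-electron oxidation turns the normally nucleophilic ring B of 1 into ortho-quinone 4, whose C6' is the β-carbon of the C4'=O enone, and the 7-phenolate of 3 (pKa about 7, so ionised at pH 8.5, while its ketal-masked ring B cannot be oxidised) adds through C8 in a Michael addition followed by tautomerisation back to the catechol, joining two natively nucleophilic carbons; the closest known reactions are the oxidative formation of C6'–C8 linked dehydrodicatechins from catechin ortho-quinone and the 1,4-arylation of ortho-quinones by phloroglucinol-type phenols, with C8 favoured over C6 as in Mannich reactions of 5,7-dihydroxyflavones and C- over O-attack favoured by the protic medium; no stereocentre is formed.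

Step 3
Reactants: 5 2',8''-biluteolin 3''',4'''-O-diphenylmethylene ketal
Product: 6 2',8''-biluteolin (target)
Conditions: H2 (1 atm), Pd(OH)2/C (20 wt%), THF/MeOH 1:1, rt, 3 h
Reagents that add atoms: none
Why: Catalytic hydrogenolysis of the two benzhydrylic C–O bonds of the ketal frees the catechol under neutral conditions, which avoids acid-induced Wessely–Moser isomerisation of the 8-aryl-5,7-dihydroxyflavone to the 6-aryl isomer and leaves the flavone C2=C3 bonds intact at 1 atm; no stereocentre is involved.

**Compound list**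
1 | luteolin, 2-(3,4-dihydroxyphenyl)-5,7-dihydroxy-4H-chromen-4-one | O=c1cc(-c2ccc(O)c(O)c2)oc2cc(O)cc(O)c12 | starting material
2 | dichlorodiphenylmethane | ClC(Cl)(c1ccccc1)c1ccccc1 | starting material
3 | luteolin 3',4'-O-diphenylmethylene ketal, 2-(2,2-diphenyl-1,3-benzodioxol-5-yl)-5,7-dihydroxy-4H-chromen-4-one | O=c1cc(-c2ccc3OC(c4ccccc4)(c4ccccc4)Oc3c2)oc2cc(O)cc(O)c12 | intermediate
4 | luteolin ortho-quinone, 4-(5,7-dihydroxy-4-oxo-4H-chromen-2-yl)cyclohexa-3,5-diene-1,2-dione (not isolated) | O=C1C(=O)C=CC(c2cc(=O)c3c(O)cc(O)cc3o2)=C1 | intermediate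
5 | 2',8''-biluteolin 3''',4'''-O-diphenylmethylene ketal, 2-[2-[2-(2,2-diphenyl-1,3-benzodioxol-5-yl)-5,7-dihydroxy-4-oxo-4H-chromen-8-yl]-4,5-dihydroxyphenyl]-5,7-dihydroxy-4H-chromen-4-one | O=c1cc(-c2cc(O)c(O)cc2-c2c(O)cc(O)c3c(=O)cc(-c4ccc5OC(c6ccccc6)(c6ccccc6)Oc5c4)oc23)oc2cc(O)cc(O)c12 | intermediate
6 | 2',8''-biluteolin, 8-[2-(5,7-dihydroxy-4-oxo-4H-chromen-2-yl)-4,5-dihydroxyphenyl]-2-(3,4-dihydroxyphenyl)-5,7-dihydroxy-4H-chromen-4-one | O=c1cc(-c2cc(O)c(O)cc2-c2c(O)cc(O)c3c(=O)cc(-c4ccc(O)c(O)c4)oc23)oc2cc(O)cc(O)c12 | target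

**Totals**
Total step count: 3. Longest linear sequence: 3 steps (1 → 3 → 5 → 6).

**Steps most likely to fail and fallbacks**

Most likely, step 2. The risks are attack through C6 instead of C8, O-arylation, slow addition of the acyl-deactivated ring A, and redox exchange between 4 and the product catechol; a reducing work-up with ascorbic acid would return product held as its quinone. The fallback sets out from 3 and comes back at 6, and fixes the regiochemistry by a pre-functionalised cross-coupling. Methylation of 3 (Me2SO4, K2CO3, acetone, reflux) gives 2-(2,2-diphenyl-1,3-benzodioxol-5-yl)-5,7-dimethoxy-4H-chromen-4-one F1, and iodination (I2, AgOAc, CH2Cl2, rt) goes to C8 of the 5,7-dimethoxy ring to give the 8-iodo compound F2. For the other half, commercial 2-bromo-4,5-dimethoxybenzaldehyde and 2'-hydroxy-4',6'-dimethoxyacetophenone are condensed (KOH, EtOH, rt) to the (E)-chalcone F3, which is cyclised oxidatively (I2 cat., DMSO, 130 °C) to 2-(2-bromo-4,5-dimethoxyphenyl)-5,7-dimethoxy-4H-chromen-4-one F4 and borylated (B2pin2, Pd(dppf)Cl2, KOAc, dioxane, 90 °C) to the pinacol boronate F5. Suzuki–Miyaura coupling of F2 and F5 (Pd(OAc)2, SPhos, K3PO4, toluene/H2O, 100 °C) gives the hexa-O-methyl biflavone ketal F6, and BBr3 (CH2Cl2, −78 °C to rt, then water) removes all six methyl groups and the ketal to give 6.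

Second, step 3. The risks are partial saturation of C2=C3, stalling because the poorly soluble hexaphenol binds the catalyst, and air sensitivity of the free catechols. The fallback sets out from 5 and comes back at 6. Acetylation of 5 (Ac2O, pyridine, DMAP, rt) gives the hexaacetate F7, which is soluble and lets any C6-linked isomer be removed on silica. Ionic hydrogenolysis of the ketal (CF3CO2H, Et3SiH, CH2Cl2, rt) gives the catechol hexaacetate F8; the acetylated 5-OH cannot take part in a Wessely–Moser reclosure under the acid. Methanolysis (K2CO3 cat., degassed MeOH, 0 °C, then acidify) gives 6.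

Third, step 1. The risks are oligomeric O-alkylation and charring at 175 °C. The fallback sets out from 1 and comes back at 6 without protection: 0.4 equiv of the luteolin is oxidised to 4 (NaIO4, pH 5, 0 °C) and added to the remaining luteolin held as its 7-phenolate at pH 8.5, so the Michael adduct is 6 itself. The product then carries two oxidisable catechols and two nucleophilic rings A, so the reaction is run to partial conversion and luteolin is recycled. This fallback makes no new compound (F0).

**Further compounds**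
F1 | step 2 | 2-(2,2-diphenyl-1,3-benzodioxol-5-yl)-5,7-dimethoxy-4H-chromen-4-one | O=c1cc(-c2ccc3OC(c4ccccc4)(c4ccccc4)Oc3c2)oc2cc(OC)cc(OC)c12
F2 | step 2 | 2-(2,2-diphenyl-1,3-benzodioxol-5-yl)-8-iodo-5,7-dimethoxy-4H-chromen-4-one | O=c1cc(-c2ccc3OC(c4ccccc4)(c4ccccc4)Oc3c2)oc2c(I)c(OC)cc(OC)c12
F3 | step 2 | (E)-3-(2-bromo-4,5-dimethoxyphenyl)-1-(2-hydroxy-4,6-dimethoxyphenyl)prop-2-en-1-one | COc1cc(O)c(C(=O)/C=C/c2cc(OC)c(OC)cc2Br)c(OC)c1
F4 | step 2 | 2-(2-bromo-4,5-dimethoxyphenyl)-5,7-dimethoxy-4H-chromen-4-one | COc1cc(OC)c2c(=O)cc(-c3cc(OC)c(OC)cc3Br)oc2c1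
F5 | step 2 | 2-[4,5-dimethoxy-2-(4,4,5,5-tetramethyl-1,3,2-dioxaborolan-2-yl)phenyl]-5,7-dimethoxy-4H-chromen-4-one | COc1cc(OC)c2c(=O)cc(-c3cc(OC)c(OC)cc3B3OC(C)(C)C(C)(C)O3)oc2c1
F6 | step 2 | 2',8''-biluteolin 5,7,3',4',5'',7''-hexamethyl ether 3''',4'''-O-diphenylmethylene ketal | COc1cc(OC)c2c(=O)cc(-c3cc(OC)c(OC)cc3-c3c(OC)cc(OC)c4c(=O)cc(-c5ccc6OC(c7ccccc7)(c7ccccc7)Oc6c5)oc34)oc2c1
F7 | step 3 | hexaacetate of 5 (5,7,3',4',5'',7''-hexa-O-acetyl, ketal retained) | O=c1cc(-c2cc(OC(C)=O)c(OC(C)=O)cc2-c2c(OC(C)=O)cc(OC(C)=O)c3c(=O)cc(-c4ccc5OC(c6ccccc6)(c6ccccc6)Oc5c4)oc23)oc2cc(OC(C)=O)cc(OC(C)=O)c12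
F8 | step 3 | 2',8''-biluteolin 5,7,3',4',5'',7''-hexaacetate (free 3''',4'''-catechol) | O=c1cc(-c2cc(OC(C)=O)c(OC(C)=O)cc2-c2c(OC(C)=O)cc(OC(C)=O)c3c(=O)cc(-c4ccc(O)c(O)c4)oc23)oc2cc(OC(C)=O)cc(OC(C)=O)c12
F0 | step 1 | none | none
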